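**Plan**
- Cuts: the lactone C1(=O)–O–C27; the pentaene single bonds C17–C18 and C23–C24 (Stille/Negishi); C2–C3 (propionate aldol); C12–C13 (methyl ketone aldol); C4–C5 and C9–C10 (double allylation of pentanedial, which is C5–C9).
- Forward: pentanedial is allylated at both ends. One allyl group is oxidised to the C11 methyl ketone (all three carbons kept) and joined to a C13–C17 iodo aldehyde. The other is cleaved later to the C3 aldehyde and extended to the C1–C17 iodo acid.
- A C18–C28 stannyl tetraene, made from (2R,3R)-butane-2,3-diol and a C18–C23 bis-stannyl triene, is attached at C17–C18. The only ring, the 28-membered lactone, closes last; six silyl ethers are then removed.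
- Stereochemistry: C5/C9 from the chiral iridium catalyst; C13 by 1,5-anti induction from the C9 ether; C11 by hydroxyl-directed anti reduction; C2/C3 and C14/C15 from one (S)-benzyloxazolidinone (boron enolate for C14/C15, titanium enolate for C2/C3); C26/C27 from the butanediol (inversion at C26).

Key step: step 1

Remark: locants follow the macrolide (C1 = lactone carbonyl, C27 = carbon bearing the ring oxygen, C28 = its methyl); TBS = tert-butyldimethylsilyl, PMB = 4-methoxybenzyl; 1 is assumed to be used as freshly distilled monomer.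

**Main chain, C3–C12**

Step 1
Reactants: 1 pentanedial; 2 allyl acetate
Product: 4 (4S,8S)-undeca-1,10-diene-4,8-diol, via hydroxy aldehyde 3 (not isolated)
Conditions: [Ir(cod)Cl]2 (5 mol %), (R)-Cl,MeO-BIPHEP (10 mol %), 4-chloro-3-nitrobenzoic acid (20 mol %), Cs2CO3 (40 mol %), i-PrOH (5 equiv), 2 (6 equiv), THF, 100 °C, sealed tube
Reagents that add atoms: none
Why: Iridium-catalysed transfer-hydrogenative carbonyl allylation: the cyclometallated C,O-benzoate complex of trivalent iridium ionises 2 to a π-allyl species that adds to each formyl group through a closed chair-like six-membered transition state, and isopropanol turns the iridium alkoxide over (acetone is released). The closest known reaction is the enantioselective allylation of aliphatic aldehydes with allyl acetate and isopropanol, and its two-directional use on dicarbonyl equivalents. No ring is closed; the new bonds are C4–C5 and C9–C10. Both new stereocentres (C5 and C9) are set by the ligand: the (R)-antipode is expected to direct allyl to the Re face of each formyl group, which gives S at both carbons, the two carbonyls reacting independently. The step needs high facial selectivity twice and complete double addition: mismatched events end in the separable meso diol, which raises the enantiopurity of 4, and excess isopropanol and 2 are meant to keep the lactol of 3 in equilibrium with the open aldehyde and away from dehydrogenation to the lactone. The product is C2-symmetric with homotopic allyl ends, so either end can be elaborated first.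

Step 2
Reactants: 4 (4S,8S)-undeca-1,10-diene-4,8-diol
Product: 5 (4S,8S)-4,8-bis(PMB-oxy)undeca-1,10-diene
Conditions: NaH, PMBCl, Bu4NI (cat.), DMF, 0 °C → rt
Reagents that add atoms: 4-methoxybenzyl chloride, SMILES COc1ccc(CCl)cc1
Why: Williamson etherification of both alkoxides touches no stereocentre and installs the alkoxy (not silyloxy) group at C9 that the later aldol needs for stereocontrol.

Step 3
Reactants: 5 (4S,8S)-4,8-bis(PMB-oxy)undeca-1,10-diene
Product: 6 (4S,8S)-4,8-bis(PMB-oxy)undec-10-en-2-one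
Conditions: PdCl2 (10 mol %), CuCl (1 equiv), O2 (1 atm), DMF/H2O 7:1, rt, stopped near half conversion (5 recovered and recycled)
Reagents that add atoms: water, SMILES O
Why: Wacker–Tsuji oxidation of a terminal alkene gives the methyl ketone (C11 carbonyl, C12 methyl); the two alkenes are homotopic, so partial conversion should give a single mono-ketone beside recoverable 5.

**Fragment A, C13–C17**

Step 4
Reactants: 7 (4S)-4-benzyl-3-propanoyl-1,3-oxazolidin-2-one; 8 3-(trimethylsilyl)prop-2-ynal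
Product: 10 (4S)-4-benzyl-3-[(2S,3S)-3-hydroxy-2-methyl-5-(trimethylsilyl)pent-4-ynoyl]-1,3-oxazolidin-2-one, via dibutylboron enolate 9 (not isolated)
Conditions: Bu2BOTf, i-Pr2NEt, CH2Cl2, −78 → 0 °C; 8, −78 → 0 °C; pH 7 buffer, MeOH, H2O2, 0 °C
Reagents that add atoms: none
Why: Evans syn-aldol: the (Z)-boron enolate adds through a Zimmerman–Traxler chair with the benzyl group of the auxiliary shielding one enolate face, which sets C14 and C15 as the syn pair of the required sense.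

Step 5
Reactants: 10 aldol adduct
Product: 11 (2S,3S)-3-hydroxy-N-methoxy-N,2-dimethyl-5-(trimethylsilyl)pent-4-ynamide
Conditions: MeNHOMe·HCl, AlMe3, CH2Cl2, −15 → 0 °C; aq. KNa tartrate
Reagents that add atoms: N,O-dimethylhydroxylamine hydrochloride, SMILES CNOC.Cl
Why: Weinreb amide formation by aluminium amide aminolysis of the N-acyloxazolidinone, assisted by the free β-hydroxyl, proceeds without epimerisation and releases the auxiliary.

Step 6
Reactants: 11 Weinreb amide
Product: 12 (2S,3S)-3-(TBS-oxy)-N-methoxy-N,2-dimethyl-5-(trimethylsilyl)pent-4-ynamide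
Conditions: TBSOTf, 2,6-lutidine, CH2Cl2, −78 → 0 °C
Reagents that add atoms: tert-butyldimethylsilyl triflate, SMILES CC(C)(C)[Si](C)(C)OS(=O)(=O)C(F)(F)F
Why: Silyl ether formation with a silyl triflate and a hindered base protects C15–OH as the fluoride-labile group kept to the end.

Step 7
Reactants: 12 silyl ether
Product: 13 (2S,3S)-3-(TBS-oxy)-N-methoxy-N,2-dimethylpent-4-ynamide
Conditions: K2CO3, MeOH, 0 °C → rt
Reagents that add atoms: none
Why: Methanolysis of the alkynyl C–Si bond (protodesilylation) leaves the secondary silyl ether and the Weinreb amide untouched.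

Step 8
Reactants: 13 terminal alkyne
Product: 15 (2S,3S,4E)-3-(TBS-oxy)-5-iodo-N-methoxy-N,2-dimethylpent-4-enamide, via vinylstannane 14 (not isolated)
Conditions: Bu3SnH, Pd(PPh3)2Cl2 (2 mol %), THF, 0 °C; then I2, CH2Cl2, 0 °C
Reagents that add atoms: iodine, SMILES II
Why: Palladium-catalysed syn-hydrostannation puts tin on the terminal carbon (the branched propargylic silyl ether blocks the internal position), and iododestannylation with retention gives the (E)-iodoalkene C16=C17.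

Step 9
Reactants: 15 iodo Weinreb amide
Product: 16 (2S,3S,4E)-3-(TBS-oxy)-5-iodo-2-methylpent-4-enal
Conditions: i-Bu2AlH, THF, −78 °C; aq. KNa tartrate
Reagents that add atoms: none
Why: Weinreb amide reduction stops at the aldehyde because of the stable aluminium chelate, so C14 is not epimerised; the aldehyde is used at once.

**Union and C1–C17 elaboration**

Step 10
Reactants: 6 methyl ketone; 16 iodo aldehyde
Product: 18 (1E,3S,4R,5R,9S,13S)-3-(TBS-oxy)-5-hydroxy-1-iodo-9,13-bis(PMB-oxy)-4-methylhexadeca-1,15-dien-7-one, via dicyclohexylboron enolate 17 (not isolated)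
Conditions: c-Hex2BCl, Et3N, Et2O, −78 → 0 °C; 16, −78 → −25 °C; pH 7 buffer, MeOH, H2O2, 0 °C
Reagents that add atoms: none
Why: Boron-mediated aldol of a β-alkoxy methyl ketone: kinetic enolisation at C12 and a boat-like transition state organised by the C9 ether oxygen give the 1,5-anti adduct, which sets C13 anti to C9, the small unsubstituted enolate being little affected by the Felkin preference of the aldehyde.

Step 11
Reactants: 18 β-hydroxy ketone
Product: 19 (1E,3S,4R,5R,7R,9S,13S)-3-(TBS-oxy)-1-iodo-9,13-bis(PMB-oxy)-4-methylhexadeca-1,15-diene-5,7-diol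
Conditions: Me4NBH(OAc)3, MeCN/AcOH 1:1, −30 → −20 °C
Reagents that add atoms: none
Why: Evans–Saksena reduction: the C13 hydroxyl binds boron and delivers hydride intramolecularly through a chair transition state, which sets C11 anti to C13 and hence syn to C9.

Step 12
Reactants: 19 anti-1,3-diol
Product: 20 (1E,3S,4R,5R,7S,9S,13S)-3,5,7-tris(TBS-oxy)-1-iodo-9,13-bis(PMB-oxy)-4-methylhexadeca-1,15-diene
Conditions: TBSOTf (3 equiv), 2,6-lutidine, CH2Cl2, −78 → 0 °C
Reagents that add atoms: tert-butyldimethylsilyl triflate, SMILES CC(C)(C)[Si](C)(C)OS(=O)(=O)C(F)(F)F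
Why: Silyl ether formation at C11 and C13 leaves no free hydroxyl next to a PMB ether, so the following oxidation cannot form an acetal.

Step 13
Reactants: 20 bis-PMB ether
Product: 21 (1E,3S,4R,5R,7S,9S,13S)-3,5,7-tris(TBS-oxy)-1-iodo-4-methylhexadeca-1,15-diene-9,13-diol
Conditions: DDQ (2.4 equiv), CH2Cl2/pH 7 buffer 10:1, 0 °C
Reagents that add atoms: none
Why: Oxidative PMB cleavage by electron transfer to DDQ and hydrolysis of the oxocarbenium ions leaves silyl ethers, the iodoalkene and the terminal alkene intact.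

Step 14
Reactants: 21 diol
Product: 22 (1E,3S,4R,5R,7S,9S,13S)-3,5,7,9,13-pentakis(TBS-oxy)-1-iodo-4-methylhexadeca-1,15-diene
Conditions: TBSOTf, 2,6-lutidine, CH2Cl2, −78 → 0 °C
Reagents that add atoms: tert-butyldimethylsilyl triflate, SMILES CC(C)(C)[Si](C)(C)OS(=O)(=O)C(F)(F)F
Why: Silyl ether formation at C5 and C9 gives uniform fluoride-labile protection from C5 to C15.

Step 15
Reactants: 22 penta-silyl ether
Product: 24 (3S,7S,9S,11R,12R,13S,14E)-3,7,9,11,13-pentakis(TBS-oxy)-15-iodo-12-methylpentadec-14-enal, via vicinal diol 23 (not isolated)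
Conditions: OsO4 (2 mol %), NMO, acetone/H2O, 0 °C → rt; then NaIO4, THF/pH 7 buffer, rt
Reagents that add atoms: N-methylmorpholine N-oxide, SMILES C[N+]1([O-])CCOCC1
Why: Dihydroxylation and periodate glycol cleavage (Johnson–Lemieux sequence) unveil C3 as the aldehyde, the monosubstituted alkene being far more reactive towards OsO4 than the electron-poor, hindered iodoalkene.

Step 16
Reactants: 24 aldehyde; 7 (4S)-4-benzyl-3-propanoyl-1,3-oxazolidin-2-one
Product: 26 (4S)-4-benzyl-3-[(2S,3R,5S,9S,11S,13R,14R,15S,16E)-3-hydroxy-17-iodo-2,14-dimethyl-5,9,11,13,15-pentakis(TBS-oxy)heptadec-16-enoyl]-1,3-oxazolidin-2-one, via trichlorotitanium enolate 25 (not isolated)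
Conditions: 7 (1.2 equiv), TiCl4 (1.05 equiv per 7), i-Pr2NEt (1.1 equiv per 7), N-methyl-2-pyrrolidinone (1 equiv per 7), CH2Cl2, 0 °C; 24, −78 → 0 °C; half-saturated aq. NH4Cl
Reagents that add atoms: none
Why: Titanium-mediated Evans syn-aldol by soft enolisation (Crimmins conditions): the chlorotitanium (Z)-enolate, with the pyrrolidinone filling the extra coordination site so that the auxiliary carbonyl stays off the metal, adds through a non-chelated Zimmerman–Traxler chair that sets C2 (S) and C3 (R) under auxiliary control, overriding the weak bias of the β-silyloxy aldehyde and giving the 3,5-anti relationship without any oxidative work-up.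

Step 17
Reactants: 26 aldol adduct
Product: 27 (4S)-4-benzyl-3-[(2S,3R,5S,9S,11S,13R,14R,15S,16E)-17-iodo-2,14-dimethyl-3,5,9,11,13,15-hexakis(TBS-oxy)heptadec-16-enoyl]-1,3-oxazolidin-2-one
Conditions: TBSOTf, 2,6-lutidine, CH2Cl2, −78 → 0 °C
Reagents that add atoms: tert-butyldimethylsilyl triflate, SMILES CC(C)(C)[Si](C)(C)OS(=O)(=O)C(F)(F)F
Why: Silyl ether formation at C3 completes the all-silyl protection.

Step 18
Reactants: 27 hexa-silyl imide
Product: 29 (2S,3R,5S,9S,11S,13R,14R,15S,16E)-3,5,9,11,13,15-hexakis(TBS-oxy)-17-iodo-2,14-dimethylheptadec-16-enoic acid, via peroxy acid 28 (not isolated)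
Conditions: LiOH, H2O2, THF/H2O 4:1, 0 °C → rt; aq. Na2SO3; 1 M HCl to pH 4
Reagents that add atoms: hydrogen peroxide, SMILES OO
Why: Hydroperoxide cleavage of the N-acyloxazolidinone occurs at the exocyclic carbonyl and sulfite reduces the peroxy acid, so the acid is freed without touching C2.

**Fragment B, C18–C28**

Step 19
Reactants: 30 (2R,3R)-butane-2,3-diol
Product: 32 (4R,5R)-4,5-dimethyl-1,3,2-dioxathiolane 2,2-dioxide, via cyclic sulfite 31 (not isolated)
Conditions: SOCl2, CH2Cl2, 0 °C → reflux; then RuCl3 (0.5 mol %), NaIO4, MeCN/H2O, 0 °C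
Reagents that add atoms: thionyl chloride, SMILES O=S(Cl)Cl; sodium periodate, SMILES [Na+].[O-]I(=O)(=O)=O
Why: Cyclic sulfite formation and ruthenium-catalysed oxidation give the cyclic sulfate, an epoxide surrogate that keeps both carbinol configurations.

Step 20
Reactants: 32 cyclic sulfate
Product: 34 (2R,3R)-3-methyl-5-(trimethylsilyl)pent-4-yn-2-ol, via lithium alkyl sulfate 33 (not isolated)
Conditions: Me3SiC≡CH, n-BuLi, THF, −78 °C; 32, THF/DMPU, −78 °C → rt; then 20% aq. H2SO4, Et2O, rt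
Reagents that add atoms: ethynyltrimethylsilane, SMILES C#C[Si](C)(C)C
Why: SN2 opening of the cyclic sulfate by the acetylide with inversion (both carbons are equivalent by symmetry) sets C26 while C27 keeps its configuration, and acid hydrolysis of the sulfate monoester frees the alcohol.

Step 21
Reactants: 34 silyl alkynol
Product: 35 (2R,3R)-3-methylpent-4-yn-2-ol
Conditions: K2CO3, MeOH, rt (volatile; carried on as a concentrated solution)
Reagents that add atoms: none
Why: Protodesilylation of the alkynyl silane by methoxide gives the terminal alkyne.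

Step 22
Reactants: 35 alkynol
Product: 37 (2R,3R,4E)-5-iodo-3-methylpent-4-en-2-ol, via vinylstannane 36 (not isolated)
Conditions: Bu3SnH, Pd(PPh3)2Cl2 (2 mol %), THF, 0 °C; then I2, CH2Cl2, 0 °C
Reagents that add atoms: iodine, SMILES II
Why: Palladium-catalysed syn-hydrostannation at the terminal carbon (the branched C26 blocks the internal position) and iododestannylation with retention give the (E)-iodoalkene C24=C25.

Step 23
Reactants: 38 (E)-1,2-bis(tributylstannyl)ethene; 39 (E)-1,2-diiodoethene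
Product: 42 (1E,3E,5E)-1,6-bis(tributylstannyl)hexa-1,3,5-triene, via vinyllithium 40 (not isolated), via vinylzinc chloride 41 (not isolated)
Conditions: 38 (2.4 equiv), n-BuLi, THF, −78 °C; ZnCl2, −78 → 0 °C; 39 (1 equiv), Pd(PPh3)4 (5 mol %), 0 °C → rt, dark
Reagents that add atoms: none
Why: Tin–lithium exchange, transmetallation to zinc and twofold Negishi coupling: the alkenylzinc transmetallates to palladium far faster than an alkenylstannane, so both stannyl ends should survive and all three double bonds stay E.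

Step 24
Reactants: 37 iodo alcohol; 42 bis-stannyl triene
Product: 43 (2R,3R,4E,6E,8E,10E)-3-methyl-11-(tributylstannyl)undeca-4,6,8,10-tetraen-2-ol
Conditions: 42 (3 equiv), Pd(MeCN)2Cl2 (5 mol %), DMF, 0 °C → rt, dark; silica treated with Et3N
Reagents that add atoms: none
Why: Stille coupling with retention of both alkene geometries forms C23–C24, the excess of bis-stannane favouring mono-coupling and leaving the distal stannyl group.

**Endgame**

Step 25
Reactants: 29 iodo acid; 43 stannyl tetraene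
Product: 44 (2S,3R,5S,9S,11S,13R,14R,15R,16E,18E,20E,22E,24E,26R,27R)-3,5,9,11,13,15-hexakis(TBS-oxy)-27-hydroxy-2,14,26-trimethyloctacosa-16,18,20,22,24-pentaenoic acid
Conditions: Pd(MeCN)2Cl2 (10 mol %), i-Pr2NEt, DMF/THF, rt, dark
Reagents that add atoms: none
Why: Stille coupling forms C17–C18 with retention of geometry and completes the all-E pentaene, the amine keeping the acid as its carboxylate so that the stannane is not protonated.

Step 26
Reactants: 44 seco acid
Product: 46 hexa-TBS macrolide (the target with all six hydroxyls as TBS ethers), via mixed anhydride 45 (not isolated)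
Conditions: 2,4,6-Cl3C6H2COCl, Et3N, THF, rt; then slow addition to DMAP, toluene, 40 °C, 1 mM, dark
Reagents that add atoms: none
Why: Yamaguchi macrolactonisation: the mixed anhydride is turned into the acylpyridinium and captured by the C27 hydroxyl under high dilution, closing the 28-membered ring without touching a stereocentre.

Step 27
Reactants: 46 hexa-TBS macrolide
Product: 47 CNP0245606.1
Conditions: HF·pyridine, pyridine, THF, 0 °C → rt, polypropylene vessel, dark; Me3SiOMe quench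
Reagents that add atoms: none
Why: Fluoride cleavage of the six silyl ethers under pyridine buffering avoids the acid that would ionise the C15 allylic alcohol next to the pentaene.

**Compound list**

1 | pentanedial | O=CCCCC=O | starting material
2 | allyl acetate | CC(=O)OCC=C | starting material
3 | (5S)-5-hydroxyoct-7-enal (in equilibrium with its lactol) | O=CCCC[C@H](O)CC=C | intermediate (not isolated)
4 | (4S,8S)-undeca-1,10-diene-4,8-diol | C=CC[C@@H](O)CCC[C@H](O)CC=C | intermediate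
5 | (4S,8S)-4,8-bis[(4-methoxyphenyl)methoxy]undeca-1,10-diene | C=CC[C@@H](OCc1ccc(OC)cc1)CCC[C@H](OCc1ccc(OC)cc1)CC=C | intermediate
6 | (4S,8S)-4,8-bis[(4-methoxyphenyl)methoxy]undec-10-en-2-one | C=CC[C@@H](OCc1ccc(OC)cc1)CCC[C@H](OCc1ccc(OC)cc1)CC(C)=O | intermediate
7 | (4S)-4-benzyl-3-propanoyl-1,3-oxazolidin-2-one | CCC(=O)N1[C@@H](Cc2ccccc2)COC1=O | starting material
8 | 3-(trimethylsilyl)prop-2-ynal | O=CC#C[Si](C)(C)C | starting material
9 | dibutylboron (Z)-enolate of 7 | C/C=C(\OB(CCCC)CCCC)N1[C@@H](Cc2ccccc2)COC1=O | intermediate (not isolated)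
10 | (4S)-4-benzyl-3-[(2S,3S)-3-hydroxy-2-methyl-5-(trimethylsilyl)pent-4-ynoyl]-1,3-oxazolidin-2-one | O=C1OC[C@H](Cc2ccccc2)N1C(=O)[C@@H](C)[C@H](O)C#C[Si](C)(C)C | intermediate
11 | (2S,3S)-3-hydroxy-N-methoxy-N,2-dimethyl-5-(trimethylsilyl)pent-4-ynamide | CON(C)C(=O)[C@@H](C)[C@H](O)C#C[Si](C)(C)C | intermediate
12 | (2S,3S)-3-(TBS-oxy)-N-methoxy-N,2-dimethyl-5-(trimethylsilyl)pent-4-ynamide | CON(C)C(=O)[C@@H](C)[C@H](O[Si](C)(C)C(C)(C)C)C#C[Si](C)(C)C | intermediate
13 | (2S,3S)-3-(TBS-oxy)-N-methoxy-N,2-dimethylpent-4-ynamide | CON(C)C(=O)[C@@H](C)[C@H](O[Si](C)(C)C(C)(C)C)C#C | intermediate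
14 | (2S,3S,4E)-3-(TBS-oxy)-N-methoxy-N,2-dimethyl-5-(tributylstannyl)pent-4-enamide | CON(C)C(=O)[C@@H](C)[C@H](O[Si](C)(C)C(C)(C)C)/C=C/[Sn](CCCC)(CCCC)CCCC | intermediate (not isolated)
15 | (2S,3S,4E)-3-(TBS-oxy)-5-iodo-N-methoxy-N,2-dimethylpent-4-enamide | CON(C)C(=O)[C@@H](C)[C@H](O[Si](C)(C)C(C)(C)C)/C=C/I | intermediate
16 | (2S,3S,4E)-3-(TBS-oxy)-5-iodo-2-methylpent-4-enal (C13–C17) | O=C[C@@H](C)[C@H](O[Si](C)(C)C(C)(C)C)/C=C/I | intermediate
17 | dicyclohexylboron enolate of 6 (enolised at C12) | C=CC[C@@H](OCc1ccc(OC)cc1)CCC[C@H](OCc1ccc(OC)cc1)CC(=C)OB(C1CCCCC1)C1CCCCC1 | intermediate (not isolated)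
18 | (1E,3S,4R,5R,9S,13S)-3-(TBS-oxy)-5-hydroxy-1-iodo-9,13-bis(PMB-oxy)-4-methylhexadeca-1,15-dien-7-one | C=CC[C@@H](OCc1ccc(OC)cc1)CCC[C@H](OCc1ccc(OC)cc1)CC(=O)C[C@@H](O)[C@@H](C)[C@H](O[Si](C)(C)C(C)(C)C)/C=C/I | intermediate
19 | (1E,3S,4R,5R,7R,9S,13S)-3-(TBS-oxy)-1-iodo-9,13-bis(PMB-oxy)-4-methylhexadeca-1,15-diene-5,7-diol | C=CC[C@@H](OCc1ccc(OC)cc1)CCC[C@H](OCc1ccc(OC)cc1)C[C@H](O)C[C@@H](O)[C@@H](C)[C@H](O[Si](C)(C)C(C)(C)C)/C=C/I | intermediate
20 | (1E,3S,4R,5R,7S,9S,13S)-3,5,7-tris(TBS-oxy)-1-iodo-9,13-bis(PMB-oxy)-4-methylhexadeca-1,15-diene | C=CC[C@@H](OCc1ccc(OC)cc1)CCC[C@H](OCc1ccc(OC)cc1)C[C@H](O[Si](C)(C)C(C)(C)C)C[C@@H](O[Si](C)(C)C(C)(C)C)[C@@H](C)[C@H](O[Si](C)(C)C(C)(C)C)/C=C/I | intermediate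
21 | (1E,3S,4R,5R,7S,9S,13S)-3,5,7-tris(TBS-oxy)-1-iodo-4-methylhexadeca-1,15-diene-9,13-diol | C=CC[C@@H](O)CCC[C@H](O)C[C@H](O[Si](C)(C)C(C)(C)C)C[C@@H](O[Si](C)(C)C(C)(C)C)[C@@H](C)[C@H](O[Si](C)(C)C(C)(C)C)/C=C/I | intermediate
22 | (1E,3S,4R,5R,7S,9S,13S)-3,5,7,9,13-pentakis(TBS-oxy)-1-iodo-4-methylhexadeca-1,15-diene | C=CC[C@@H](O[Si](C)(C)C(C)(C)C)CCC[C@H](O[Si](C)(C)C(C)(C)C)C[C@H](O[Si](C)(C)C(C)(C)C)C[C@@H](O[Si](C)(C)C(C)(C)C)[C@@H](C)[C@H](O[Si](C)(C)C(C)(C)C)/C=C/I | intermediate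
23 | vicinal diol from dihydroxylation of the terminal alkene of 22 (both epimers at the new carbinol) | OCC(O)C[C@@H](O[Si](C)(C)C(C)(C)C)CCC[C@H](O[Si](C)(C)C(C)(C)C)C[C@H](O[Si](C)(C)C(C)(C)C)C[C@@H](O[Si](C)(C)C(C)(C)C)[C@@H](C)[C@H](O[Si](C)(C)C(C)(C)C)/C=C/I | intermediate (not isolated)
24 | (3S,7S,9S,11R,12R,13S,14E)-3,7,9,11,13-pentakis(TBS-oxy)-15-iodo-12-methylpentadec-14-enal (C3–C17) | O=CC[C@@H](O[Si](C)(C)C(C)(C)C)CCC[C@H](O[Si](C)(C)C(C)(C)C)C[C@H](O[Si](C)(C)C(C)(C)C)C[C@@H](O[Si](C)(C)C(C)(C)C)[C@@H](C)[C@H](O[Si](C)(C)C(C)(C)C)/C=C/I | intermediate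
25 | trichlorotitanium (Z)-enolate of 7 | C/C=C(\O[Ti](Cl)(Cl)Cl)N1[C@@H](Cc2ccccc2)COC1=O | intermediate (not isolated)
26 | (4S)-4-benzyl-3-[(2S,3R,5S,9S,11S,13R,14R,15S,16E)-3-hydroxy-17-iodo-2,14-dimethyl-5,9,11,13,15-pentakis(TBS-oxy)heptadec-16-enoyl]-1,3-oxazolidin-2-one | O=C1OC[C@H](Cc2ccccc2)N1C(=O)[C@@H](C)[C@H](O)C[C@@H](O[Si](C)(C)C(C)(C)C)CCC[C@H](O[Si](C)(C)C(C)(C)C)C[C@H](O[Si](C)(C)C(C)(C)C)C[C@@H](O[Si](C)(C)C(C)(C)C)[C@@H](C)[C@H](O[Si](C)(C)C(C)(C)C)/C=C/I | intermediate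
27 | C3-TBS ether of 26 (hexa-silyl imide) | O=C1OC[C@H](Cc2ccccc2)N1C(=O)[C@@H](C)[C@H](O[Si](C)(C)C(C)(C)C)C[C@@H](O[Si](C)(C)C(C)(C)C)CCC[C@H](O[Si](C)(C)C(C)(C)C)C[C@H](O[Si](C)(C)C(C)(C)C)C[C@@H](O[Si](C)(C)C(C)(C)C)[C@@H](C)[C@H](O[Si](C)(C)C(C)(C)C)/C=C/I | intermediate
28 | peroxy acid corresponding to 29 | OOC(=O)[C@@H](C)[C@H](O[Si](C)(C)C(C)(C)C)C[C@@H](O[Si](C)(C)C(C)(C)C)CCC[C@H](O[Si](C)(C)C(C)(C)C)C[C@H](O[Si](C)(C)C(C)(C)C)C[C@@H](O[Si](C)(C)C(C)(C)C)[C@@H](C)[C@H](O[Si](C)(C)C(C)(C)C)/C=C/I | intermediate (not isolated)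
29 | (2S,3R,5S,9S,11S,13R,14R,15S,16E)-3,5,9,11,13,15-hexakis(TBS-oxy)-17-iodo-2,14-dimethylheptadec-16-enoic acid (C1–C17) | OC(=O)[C@@H](C)[C@H](O[Si](C)(C)C(C)(C)C)C[C@@H](O[Si](C)(C)C(C)(C)C)CCC[C@H](O[Si](C)(C)C(C)(C)C)C[C@H](O[Si](C)(C)C(C)(C)C)C[C@@H](O[Si](C)(C)C(C)(C)C)[C@@H](C)[C@H](O[Si](C)(C)C(C)(C)C)/C=C/I | intermediate
30 | (2R,3R)-butane-2,3-diol | C[C@@H](O)[C@@H](C)O | starting material
31 | (4R,5R)-4,5-dimethyl-1,3,2-dioxathiolane 2-oxide | C[C@@H](OS1=O)[C@@H](C)O1 | intermediate (not isolated)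
32 | (4R,5R)-4,5-dimethyl-1,3,2-dioxathiolane 2,2-dioxide | C[C@@H](OS1(=O)=O)[C@@H](C)O1 | intermediate
33 | lithium (2R,3R)-3-methyl-5-(trimethylsilyl)pent-4-yn-2-yl sulfate | C[Si](C)(C)C#C[C@@H](C)[C@@H](C)OS(=O)(=O)[O-].[Li+] | intermediate (not isolated)
34 | (2R,3R)-3-methyl-5-(trimethylsilyl)pent-4-yn-2-ol | C[Si](C)(C)C#C[C@@H](C)[C@@H](C)O | intermediate
35 | (2R,3R)-3-methylpent-4-yn-2-ol | C#C[C@@H](C)[C@@H](C)O | intermediate
36 | (2R,3R,4E)-3-methyl-5-(tributylstannyl)pent-4-en-2-ol | CCCC[Sn](CCCC)(CCCC)/C=C/[C@@H](C)[C@@H](C)O | intermediate (not isolated)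
37 | (2R,3R,4E)-5-iodo-3-methylpent-4-en-2-ol (C24–C28) | I/C=C/[C@@H](C)[C@@H](C)O | intermediate
38 | (E)-1,2-bis(tributylstannyl)ethene | CCCC[Sn](CCCC)(CCCC)/C=C/[Sn](CCCC)(CCCC)CCCC | starting material
39 | (E)-1,2-diiodoethene | I/C=C/I | starting material
40 | [(E)-2-(tributylstannyl)ethenyl]lithium | [Li]/C=C/[Sn](CCCC)(CCCC)CCCC | intermediate (not isolated)
41 | chloro[(E)-2-(tributylstannyl)ethenyl]zinc | Cl[Zn]/C=C/[Sn](CCCC)(CCCC)CCCC | intermediate (not isolated)
42 | (1E,3E,5E)-1,6-bis(tributylstannyl)hexa-1,3,5-triene (C18–C23) | CCCC[Sn](CCCC)(CCCC)/C=C/C=C/C=C/[Sn](CCCC)(CCCC)CCCC | intermediate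
43 | (2R,3R,4E,6E,8E,10E)-3-methyl-11-(tributylstannyl)undeca-4,6,8,10-tetraen-2-ol (C18–C28) | CCCC[Sn](CCCC)(CCCC)/C=C/C=C/C=C/C=C/[C@@H](C)[C@@H](C)O | intermediate
44 | (2S,3R,5S,9S,11S,13R,14R,15R,16E,18E,20E,22E,24E,26R,27R)-3,5,9,11,13,15-hexakis(TBS-oxy)-27-hydroxy-2,14,26-trimethyloctacosa-16,18,20,22,24-pentaenoic acid | OC(=O)[C@@H](C)[C@H](O[Si](C)(C)C(C)(C)C)C[C@@H](O[Si](C)(C)C(C)(C)C)CCC[C@H](O[Si](C)(C)C(C)(C)C)C[C@H](O[Si](C)(C)C(C)(C)C)C[C@@H](O[Si](C)(C)C(C)(C)C)[C@@H](C)[C@H](O[Si](C)(C)C(C)(C)C)/C=C/C=C/C=C/C=C/C=C/[C@@H](C)[C@@H](C)O | intermediate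
45 | mixed anhydride of 44 with 2,4,6-trichlorobenzoic acid | Clc1cc(Cl)c(C(=O)OC(=O)[C@@H](C)[C@H](O[Si](C)(C)C(C)(C)C)C[C@@H](O[Si](C)(C)C(C)(C)C)CCC[C@H](O[Si](C)(C)C(C)(C)C)C[C@H](O[Si](C)(C)C(C)(C)C)C[C@@H](O[Si](C)(C)C(C)(C)C)[C@@H](C)[C@H](O[Si](C)(C)C(C)(C)C)/C=C/C=C/C=C/C=C/C=C/[C@@H](C)[C@@H](C)O)c(Cl)c1 | intermediate (not isolated)
46 | (3S,4R,6S,10S,12S,14R,15R,16R,17E,19E,21E,23E,25E,27R,28R)-4,6,10,12,14,16-hexakis(TBS-oxy)-3,15,27,28-tetramethyl-1-oxacyclooctacosa-17,19,21,23,25-pentaen-2-one | C[C@H]1[C@H](O[Si](C)(C)C(C)(C)C)/C=C/C=C/C=C/C=C/C=C/[C@@H](C)[C@@H](C)OC(=O)[C@@H](C)[C@H](O[Si](C)(C)C(C)(C)C)C[C@@H](O[Si](C)(C)C(C)(C)C)CCC[C@H](O[Si](C)(C)C(C)(C)C)C[C@H](O[Si](C)(C)C(C)(C)C)C[C@H]1O[Si](C)(C)C(C)(C)C | intermediate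
47 | CNP0245606.1, (3S,4R,6S,10S,12S,14R,15R,16R,17E,19E,21E,23E,25E,27R,28R)-4,6,10,12,14,16-hexahydroxy-3,15,27,28-tetramethyl-1-oxacyclooctacosa-17,19,21,23,25-pentaen-2-one | C[C@H]1[C@H](O)/C=C/C=C/C=C/C=C/C=C/[C@@H](C)[C@@H](C)OC(=O)[C@@H](C)[C@H](O)C[C@@H](O)CCC[C@H](O)C[C@H](O)C[C@H]1O | target

**Count and risks**

Total: 27 steps. Longest linear sequence: 18 steps (7 and 8 through 16, 18, 29 and 44 to 47, i.e. steps 4–18 and 25–27); from pentanedial the count is 15.

Steps most likely to fail: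

1. Step 1. After the first addition the hydroxy aldehyde may rest as its lactol and be dehydrogenated to the lactone, or the dialdehyde may oligomerise, so the second allylation stays incomplete. Fallback, from 1: double allylboration with (+)-B-allyldiisopinocampheylborane (from (+)-Ipc2BOMe and allylmagnesium bromide, salt-free, Et2O, −78 °C), the antipode that attacks the Re face, should give the bis(diisopinocampheylborinate) F1. In F1 the first carbinol stays capped on boron, so no lactol can form. Oxidative work-up (NaOH, H2O2) releases the diol and the route is rejoined at 4.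

2. Step 10. The 1,5-anti preference of the enolate has to override the Felkin preference of the α-methyl aldehyde, so facial selectivity at C13 may be poor.

3. Step 26. Ring closure of the hindered acid onto the hindered C27 alcohol may be slow, with oligomerisation or isomerisation of the pentaene on prolonged warming. Fallback, from 29 and 43: activation of 29 as the mixed anhydride F2 (2,4,6-Cl3C6H2COCl, Et3N) and intermolecular esterification with the C27 hydroxyl of 43 (DMAP, toluene, rt) should give the iodo stannyl ester F3. Intramolecular Stille coupling of F3 at C17–C18 (Pd2(dba)3, AsPh3, i-Pr2NEt, DMF, 1 mM, rt, dark) then closes the 28-membered ring. This replaces steps 25 and 26 and rejoins the route at 46.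

**Further compounds**

F1 | step 1 | bis(diisopinocampheylborinate) of 4 | C=CC[C@@H](OB([C@H]1C[C@H]2C[C@@H]([C@@H]1C)C2(C)C)[C@H]1C[C@H]2C[C@@H]([C@@H]1C)C2(C)C)CCC[C@H](OB([C@H]1C[C@H]2C[C@@H]([C@@H]1C)C2(C)C)[C@H]1C[C@H]2C[C@@H]([C@@H]1C)C2(C)C)CC=C
F2 | step 26 | mixed anhydride of 29 with 2,4,6-trichlorobenzoic acid | Clc1cc(Cl)c(C(=O)OC(=O)[C@@H](C)[C@H](O[Si](C)(C)C(C)(C)C)C[C@@H](O[Si](C)(C)C(C)(C)C)CCC[C@H](O[Si](C)(C)C(C)(C)C)C[C@H](O[Si](C)(C)C(C)(C)C)C[C@@H](O[Si](C)(C)C(C)(C)C)[C@@H](C)[C@H](O[Si](C)(C)C(C)(C)C)/C=C/I)c(Cl)c1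
F3 | step 26 | ester of 29 with the C27 hydroxyl of 43 (C17 iodide and C18 stannane) | CCCC[Sn](CCCC)(CCCC)/C=C/C=C/C=C/C=C/[C@@H](C)[C@@H](C)OC(=O)[C@@H](C)[C@H](O[Si](C)(C)C(C)(C)C)C[C@@H](O[Si](C)(C)C(C)(C)C)CCC[C@H](O[Si](C)(C)C(C)(C)C)C[C@H](O[Si](C)(C)C(C)(C)C)C[C@@H](O[Si](C)(C)C(C)(C)C)[C@@H](C)[C@H](O[Si](C)(C)C(C)(C)C)/C=C/I
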